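**Retrosynthetic overview**
1. Target 27 ⇐ bicyclic trimethyl ester 24: C7 ester → CHO by way of the diol, then SN2 demethylation of the two ring‑A esters as the last step.
2. 24 ⇐ caesium oxalate 13 (ring A) + chloro enone ester 23: one photoredox cascade makes the C9–C10 bond and closes ring D (C8–C15).
3. 23 ⇐ cyclopentanone β‑keto ester 18 by one‑carbon ring expansion (key step; builds ring C as a 2‑ene‑1,4‑dicarbonyl); 18 ⇐ Rh‑catalysed asymmetric isopropenyl addition to cyclopentenone (sets C13).
4. 13 ⇐ ring A by asymmetric Robinson annulation (C4), CBS reduction and reductive transposition (C5), hydration and oxalate formation.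
5. Ring order: A (step 2), C (step 9, ring expansion), D (step 11).

Assumption: locants C1–C20 in the text are those of the 6,7‑seco‑kaurane skeleton of the target (C4/C5 carry the acids C19/C6, C10 is the ring‑A carbon bonded to C9, C8 carries the formyl carbon C7, C11 is the ketone, C13 is the other bridgehead, C16=C17 is the exocyclic alkene).

Step 1
Reactants: 1 methyl propanoate; 2 dimethyl oxalate
Product: 3 dimethyl 2-methyl-3-oxobutanedioate
Conditions: NaOMe, Et2O/MeOH, 0 → 23 °C; aq. HCl
Reagents that add atoms: none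
Why: Crossed Claisen condensation in which the propanoate enolate acylates the non‑enolisable oxalate and the acidic product enolate drives the equilibrium; the new CH centre is labile and is fixed in step 2.

Step 2
Reactants: 3 dimethyl 2-methyl-3-oxobutanedioate; 4 pent-1-en-3-one
Product: 6 dimethyl (1R)-1,3-dimethyl-4-oxocyclohex-2-ene-1,2-dicarboxylate, via Michael adduct 5 (not isolated)
Conditions: 9-O-benzylcupreidine (10 mol %), CH2Cl2, −20 °C; then TsOH·H2O (20 mol %), PhMe, reflux, Dean–Stark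
Reagents that add atoms: none
Why: Bifunctional 6′‑OH cinchona catalysis of the Michael addition of the α‑substituted β‑keto ester sets the quaternary C4 centre (R; pseudo‑enantiomeric catalyst chosen for this sense), and acid‑mediated intramolecular aldol condensation of the ethyl‑ketone CH2 onto the α‑keto ester carbonyl completes a Robinson annulation to ring A.

Step 3
Reactants: 6 dimethyl (1R)-1,3-dimethyl-4-oxocyclohex-2-ene-1,2-dicarboxylate
Product: 7 dimethyl (1R,4S)-4-hydroxy-1,3-dimethylcyclohex-2-ene-1,2-dicarboxylate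
Conditions: (R)-Me-CBS (20 mol %), BH3·SMe2, THF, −30 °C
Reagents that add atoms: none
Why: Corey–Bakshi–Shibata 1,2‑reduction is reagent‑controlled (enone alkene as the large group) and gives the 4S carbinol independently of the remote quaternary centre.

Step 4
Reactants: 7 dimethyl (1R,4S)-4-hydroxy-1,3-dimethylcyclohex-2-ene-1,2-dicarboxylate
Product: 10 dimethyl (1R,2S)-1,3-dimethylcyclohex-3-ene-1,2-dicarboxylate, via sulfonylhydrazine adduct 8 (not isolated), via allylic diazene 9 (not isolated)
Conditions: 2-nitrobenzenesulfonylhydrazide (NBSH), PPh3, DEAD, THF, −30 → 23 °C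
Reagents that add atoms: none
Why: Myers reductive 1,3‑transposition: Mitsunobu displacement inverts the carbinol, sulfinate loss gives the allylic diazene, and suprafacial retro‑ene loss of N2 delivers H to C5 on the face of the C–N bond, which sets C5 (ester cis to the C4 ester) and moves the alkene to C10=C1.

Step 5
Reactants: 10 dimethyl (1R,2S)-1,3-dimethylcyclohex-3-ene-1,2-dicarboxylate
Product: 11 dimethyl (1R,2R)-3-hydroxy-1,3-dimethylcyclohexane-1,2-dicarboxylate (C3 epimers)
Conditions: Co(acac)2 (20 mol %), PhSiH3, O2 (1 atm), THF, 23 °C; aq. Na2S2O3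
Reagents that add atoms: dioxygen, O=O
Why: Mukaiyama hydration (Markovnikov hydrogen‑atom transfer, O2 trapping, reduction) gives the tertiary C10 alcohol; its configuration is irrelevant because C10 becomes a planar radical in step 11.

Step 6
Reactants: 11 dimethyl (1R,2R)-3-hydroxy-1,3-dimethylcyclohexane-1,2-dicarboxylate
Product: 13 caesium 2-{[(2R,3R)-2,3-bis(methoxycarbonyl)-1,3-dimethylcyclohexyl]oxy}-2-oxoacetate (C1 epimers), via methyl oxalate 12 (not isolated)
Conditions: ClCOCO2Me, Et3N, DMAP (cat.), CH2Cl2, 0 °C; then CsOH (1.0 equiv), THF/H2O, 23 °C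
Reagents that add atoms: methyl chlorooxoacetate, COC(=O)C(=O)Cl; caesium hydroxide, [Cs+].[OH-]
Why: Acylation of the tertiary alcohol followed by selective saponification of the activated, unhindered oxalate methyl ester gives the stable tert‑alkyl caesium oxalate radical precursor.

Step 7
Reactants: 14 cyclopent-2-en-1-one; 15 potassium trifluoro(prop-1-en-2-yl)borate
Product: 16 (3S)-3-(prop-1-en-2-yl)cyclopentan-1-one
Conditions: [Rh(cod)2]PF6 (3 mol %), (S)-BINAP (3.3 mol %), PhMe/H2O, 100 °C
Reagents that add atoms: none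
Why: Hayashi–Miyaura rhodium‑catalysed asymmetric 1,4‑addition; the (S)-BINAP–Rh alkenyl species adds to one enone face and sets the future C13 centre (S).

Step 8
Reactants: 16 (3S)-3-(prop-1-en-2-yl)cyclopentan-1-one; 17 dimethyl carbonate
Product: 18 methyl (4S)-2-oxo-4-(prop-1-en-2-yl)cyclopentane-1-carboxylate
Conditions: NaH, THF, reflux; aq. HCl
Reagents that add atoms: none
Why: Equilibrating C‑acylation (crossed Claisen) places the ester on the less hindered α‑carbon remote from the 3‑substituent; the ester‑bearing carbon is enolised and needs no control.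

Step 9
Reactants: 18 methyl (4S)-2-oxo-4-(prop-1-en-2-yl)cyclopentane-1-carboxylate; 19 diiodomethane
Product: 22 methyl (5S)-3-oxo-5-(prop-1-en-2-yl)cyclohex-1-ene-1-carboxylate, via zinc ester enolate 20 (not isolated), via tertiary iodide 21 (not isolated)
Conditions: Et2Zn (2.2 equiv), CH2I2 (2.2 equiv), CH2Cl2, 0 °C, 30 min; I2, 0 °C; then DBU, 0 → 23 °C
Reagents that add atoms: none
Why: Key ring expansion by zinc‑carbenoid homologation of the β‑keto ester (Zercher reaction): the zinc enolate is cyclopropanated, the donor–acceptor cyclopropane alkoxide fragments at the old CO–Cα bond so that CH2 (C9) is inserted between C11 and C8 (five‑ to six‑membered ring), and the resulting zinc ester enolate is iodinated and dehydroiodinated to the cyclic 2‑ene‑1,4‑dicarbonyl; C13 is untouched and the limiting, short‑lived carbenoid spares the isolated alkene.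

Step 10
Reactants: 22 methyl (5S)-3-oxo-5-(prop-1-en-2-yl)cyclohex-1-ene-1-carboxylate
Product: 23 methyl (5S)-5-(3-chloroprop-1-en-2-yl)-3-oxocyclohex-1-ene-1-carboxylate
Conditions: Ca(OCl)2, CO2 (s), CH2Cl2/H2O, 0 °C
Reagents that add atoms: calcium hypochlorite, [Ca+2].[O-]Cl.[O-]Cl
Why: Ene‑type allylic chlorination of the electron‑rich 1,1‑disubstituted alkene by HOCl (as known for carvone) leaves the electron‑poor ring alkene and the stereocentre alone.

Step 11
Reactants: 13 caesium 2-{[(2R,3R)-2,3-bis(methoxycarbonyl)-1,3-dimethylcyclohexyl]oxy}-2-oxoacetate; 23 methyl (5S)-5-(3-chloroprop-1-en-2-yl)-3-oxocyclohex-1-ene-1-carboxylate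
Product: 24 methyl (1R,2S,5S)-2-[(1S,2S,3R)-2,3-bis(methoxycarbonyl)-1,3-dimethylcyclohexyl]-6-methylidene-3-oxobicyclo[3.2.1]octane-1-carboxylate
Conditions: 13 (1.5 equiv), Ir[dF(CF3)ppy]2(dtbbpy)PF6 (2 mol %), dry DMF/DME, 450 nm LEDs, 40 °C
Reagents that add atoms: none
Why: Proposed new method: photo‑oxidation of the tert‑alkyl oxalate gives, after loss of two CO2, the C10 radical, which adds to the unsubstituted C9 of the ene‑dicarbonyl anti to the C5 ester of ring A (sets C10) and on the enone face away from the pseudo‑axial H atoms at C12/C14 (C10 trans to the C13 side chain, sets C9 kinetically), the resulting α‑ester C8 radical is reduced by Ir(II) to the ester enolate (radical–polar crossover), and this enolate closes ring D by 5‑exo‑tet SN2 on the allylic chloride, which can only bridge cis to C13 (sets C8); the closest known chemistry is the photoredox Giese coupling of tertiary alkyl oxalates with enones and radical–polar crossover annulations of halide‑bearing acceptors, which have not been combined to close a bridged ring.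

Step 12
Reactants: 24 methyl (1R,2S,5S)-2-[(1S,2S,3R)-2,3-bis(methoxycarbonyl)-1,3-dimethylcyclohexyl]-6-methylidene-3-oxobicyclo[3.2.1]octane-1-carboxylate
Product: 25 dimethyl (1R,2S,3S)-3-[(1R,2S,5S)-3-hydroxy-1-(hydroxymethyl)-6-methylidenebicyclo[3.2.1]octan-2-yl]-1,3-dimethylcyclohexane-1,2-dicarboxylate (carbinol epimers at C11)
Conditions: LiBH4 (3 equiv), THF, 0 → 23 °C; aq. NH4Cl
Reagents that add atoms: none
Why: Hydride reduction takes the ketone first and then the C7 ester with help from the neighbouring alkoxyborohydride, while the two ring‑A esters flanked by quaternary carbons are expected to survive; the new carbinol centre is removed in step 13.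

Step 13
Reactants: 25 dimethyl (1R,2S,3S)-3-[(1R,2S,5S)-3-hydroxy-1-(hydroxymethyl)-6-methylidenebicyclo[3.2.1]octan-2-yl]-1,3-dimethylcyclohexane-1,2-dicarboxylate
Product: 26 dimethyl (1R,2S,3S)-3-[(1R,2S,5S)-1-formyl-6-methylidene-3-oxobicyclo[3.2.1]octan-2-yl]-1,3-dimethylcyclohexane-1,2-dicarboxylate
Conditions: Dess–Martin periodinane (3 equiv), NaHCO3, CH2Cl2, 23 °C
Reagents that add atoms: none
Why: Dess–Martin oxidation gives the non‑enolisable aldehyde and restores the ketone under buffered conditions that do not epimerise C9.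

Step 14
Reactants: 26 dimethyl (1R,2S,3S)-3-[(1R,2S,5S)-1-formyl-6-methylidene-3-oxobicyclo[3.2.1]octan-2-yl]-1,3-dimethylcyclohexane-1,2-dicarboxylate
Product: 27 (1R,2S,3S)-3-[(1R,2S,5S)-1-formyl-6-methylidene-3-oxobicyclo[3.2.1]octan-2-yl]-1,3-dimethylcyclohexane-1,2-dicarboxylic acid
Conditions: LiI (10 equiv), EtOAc, reflux; aq. HCl
Reagents that add atoms: none
Why: SN2 O‑demethylation of the hindered methyl esters by iodide (LiI ester cleavage) avoids hydroxide, so the aldehyde, the exocyclic alkene and the kinetically set C9 centre are left alone.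

**Compound list**
1 | methyl propanoate | CCC(=O)OC | starting material
2 | dimethyl oxalate | COC(=O)C(=O)OC | starting material
3 | dimethyl 2-methyl-3-oxobutanedioate | COC(=O)C(C)C(=O)C(=O)OC | intermediate
4 | pent-1-en-3-one | CCC(=O)C=C | starting material
5 | dimethyl (2R)-2-methyl-3-oxo-2-(3-oxopentyl)butanedioate | CCC(=O)CC[C@@](C)(C(=O)OC)C(=O)C(=O)OC | intermediate (not isolated)
6 | dimethyl (1R)-1,3-dimethyl-4-oxocyclohex-2-ene-1,2-dicarboxylate | CC1=C(C(=O)OC)[C@](C)(C(=O)OC)CCC1=O | intermediate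
7 | dimethyl (1R,4S)-4-hydroxy-1,3-dimethylcyclohex-2-ene-1,2-dicarboxylate | CC1=C(C(=O)OC)[C@](C)(C(=O)OC)CC[C@@H]1O | intermediate
8 | dimethyl (1R,4R)-1,3-dimethyl-4-[1-(2-nitrobenzenesulfonyl)hydrazin-1-yl]cyclohex-2-ene-1,2-dicarboxylate | CC1=C(C(=O)OC)[C@](C)(C(=O)OC)CC[C@H]1N(N)S(=O)(=O)c1ccccc1[N+](=O)[O-] | intermediate (not isolated)
9 | dimethyl (1R,4R)-4-diazenyl-1,3-dimethylcyclohex-2-ene-1,2-dicarboxylate | CC1=C(C(=O)OC)[C@](C)(C(=O)OC)CC[C@H]1N=N | intermediate (not isolated)
10 | dimethyl (1R,2S)-1,3-dimethylcyclohex-3-ene-1,2-dicarboxylate | CC1=CCC[C@@](C)(C(=O)OC)[C@H]1C(=O)OC | intermediate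
11 | dimethyl (1R,2R)-3-hydroxy-1,3-dimethylcyclohexane-1,2-dicarboxylate (C3 epimers) | CC1(O)CCC[C@@](C)(C(=O)OC)[C@H]1C(=O)OC | intermediate
12 | (2R,3R)-2,3-bis(methoxycarbonyl)-1,3-dimethylcyclohexyl methyl oxalate (C1 epimers) | COC(=O)C(=O)OC1(C)CCC[C@@](C)(C(=O)OC)[C@H]1C(=O)OC | intermediate (not isolated)
13 | caesium 2-{[(2R,3R)-2,3-bis(methoxycarbonyl)-1,3-dimethylcyclohexyl]oxy}-2-oxoacetate (C1 epimers) | [Cs+].[O-]C(=O)C(=O)OC1(C)CCC[C@@](C)(C(=O)OC)[C@H]1C(=O)OC | intermediate
14 | cyclopent-2-en-1-one | O=C1C=CCC1 | starting material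
15 | potassium trifluoro(prop-1-en-2-yl)borate | [K+].CC(=C)[B-](F)(F)F | starting material
16 | (3S)-3-(prop-1-en-2-yl)cyclopentan-1-one | CC(=C)[C@@H]1CC(=O)CC1 | intermediate
17 | dimethyl carbonate | COC(=O)OC | starting material
18 | methyl (4S)-2-oxo-4-(prop-1-en-2-yl)cyclopentane-1-carboxylate (C1 labile) | COC(=O)C1C[C@H](C(C)=C)CC1=O | intermediate
19 | diiodomethane | ICI | starting material
20 | methyl (5R)-1-(ethylzincio)-3-oxo-5-(prop-1-en-2-yl)cyclohexane-1-carboxylate (same C5 geometry as in 18; C1 unspecified) | CC[Zn]C1(C(=O)OC)C[C@H](C(C)=C)CC(=O)C1 | intermediate (not isolated)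
21 | methyl (5R)-1-iodo-3-oxo-5-(prop-1-en-2-yl)cyclohexane-1-carboxylate (same C5 geometry as in 18; C1 unspecified) | COC(=O)C1(I)C[C@H](C(C)=C)CC(=O)C1 | intermediate (not isolated)
22 | methyl (5S)-3-oxo-5-(prop-1-en-2-yl)cyclohex-1-ene-1-carboxylate | COC(=O)C1=CC(=O)C[C@@H](C(C)=C)C1 | intermediate
23 | methyl (5S)-5-(3-chloroprop-1-en-2-yl)-3-oxocyclohex-1-ene-1-carboxylate | COC(=O)C1=CC(=O)C[C@@H](C(=C)CCl)C1 | intermediate
24 | methyl (1R,2S,5S)-2-[(1S,2S,3R)-2,3-bis(methoxycarbonyl)-1,3-dimethylcyclohexyl]-6-methylidene-3-oxobicyclo[3.2.1]octane-1-carboxylate | C=C1C[C@]2(C(=O)OC)C[C@H]1CC(=O)[C@H]2[C@]1(C)CCC[C@@](C)(C(=O)OC)[C@H]1C(=O)OC | intermediate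
25 | dimethyl (1R,2S,3S)-3-[(1R,2S,5S)-3-hydroxy-1-(hydroxymethyl)-6-methylidenebicyclo[3.2.1]octan-2-yl]-1,3-dimethylcyclohexane-1,2-dicarboxylate (carbinol epimers) | C=C1C[C@]2(CO)C[C@H]1CC(O)[C@H]2[C@]1(C)CCC[C@@](C)(C(=O)OC)[C@H]1C(=O)OC | intermediate
26 | dimethyl (1R,2S,3S)-3-[(1R,2S,5S)-1-formyl-6-methylidene-3-oxobicyclo[3.2.1]octan-2-yl]-1,3-dimethylcyclohexane-1,2-dicarboxylate | C=C1C[C@]2(C=O)C[C@H]1CC(=O)[C@H]2[C@]1(C)CCC[C@@](C)(C(=O)OC)[C@H]1C(=O)OC | intermediate
27 | (1R,2S,3S)-3-[(1R,2S,5S)-1-formyl-6-methylidene-3-oxobicyclo[3.2.1]octan-2-yl]-1,3-dimethylcyclohexane-1,2-dicarboxylic acid | C=C1C[C@]2(C=O)C[C@H]1CC(=O)[C@H]2[C@]1(C)CCC[C@@](C)(C(=O)O)[C@H]1C(=O)O | target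

**Totals and risks**

Total step count: 14. Longest linear sequence: 10 (steps 1–6, then 11–14); the second branch (steps 7–10) joins at step 11.

Step 11 (the proposed cascade) is the most likely to fail: the enolate may be protonated before it alkylates, and the facial selectivity at C9 is unproven. The fallback separates the events and sets C9 thermodynamically before ring closure. It sets out from 13 and 22: the known photoredox oxalate coupling in wet DME/DMF gives the protonated adduct, and NaOMe/MeOH equilibration of its two epimerisable centres gives the all‑equatorial methyl (1R,2R,5S)-2-[(1S,2S,3R)-2,3-bis(methoxycarbonyl)-1,3-dimethylcyclohexyl]-3-oxo-5-(prop-1-en-2-yl)cyclohexane-1-carboxylate F3 (ring A trans to the C13 side chain). Ene chlorination with Ca(OCl)2/CO2 gives the allylic chloride F4. LDA (2.2 equiv; ketone enolate towards C12, then ester enolate at C8) closes ring D by 5‑exo‑tet alkylation without touching C9, and the route is rejoined at 24.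

Step 2 is risky because the enantioselectivity of the catalytic Michael addition of this unusual α‑keto ester donor is uncertain. The fallback uses a stoichiometric auxiliary. It sets out from 3: condensation with (R)-1-phenylethylamine (or its antipode, as needed for the R centre) gives dimethyl 2-methyl-3-{[(1R)-1-phenylethyl]amino}but-2-enedioate F1. Auxiliary‑controlled Michael addition to 4 gives dimethyl (2R)-2-methyl-2-(3-oxopentyl)-3-{[(1R)-1-phenylethyl]imino}butanedioate F2. Aqueous AcOH hydrolysis releases 5, which is cyclised with TsOH as in step 2, and the route is rejoined at 6.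

Step 12 is risky because the C7 ester may not be reduced selectively over the two ring‑A esters. The fallback differentiates the carboxyl groups through the ring‑A anhydride. It sets out from 24: LiI cleaves all three methyl esters to (1R,2S,3S)-3-[(1R,2S,5S)-1-carboxy-6-methylidene-3-oxobicyclo[3.2.1]octan-2-yl]-1,3-dimethylcyclohexane-1,2-dicarboxylic acid F5. Ac2O closes the cis C6/C19 anhydride and leaves the C7 acid, giving the anhydride acid F6. (COCl)2 then EtSH/pyridine gives the S‑ethyl thioester anhydride F7, and Fukuyama reduction (Et3SiH, Pd/C) gives the aldehyde anhydride F8. Mild aqueous hydrolysis (THF/H2O) opens the anhydride, and the route is rejoined at 27.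

**Further compounds**
F1 | step 2 | dimethyl 2-methyl-3-{[(1R)-1-phenylethyl]amino}but-2-enedioate | COC(=O)C(C)=C(N[C@H](C)c1ccccc1)C(=O)OC
F2 | step 2 | dimethyl (2R)-2-methyl-2-(3-oxopentyl)-3-{[(1R)-1-phenylethyl]imino}butanedioate | CCC(=O)CC[C@@](C)(C(=O)OC)C(=N[C@H](C)c1ccccc1)C(=O)OC
F3 | step 11 | methyl (1R,2R,5S)-2-[(1S,2S,3R)-2,3-bis(methoxycarbonyl)-1,3-dimethylcyclohexyl]-3-oxo-5-(prop-1-en-2-yl)cyclohexane-1-carboxylate | COC(=O)[C@@H]2C[C@H](C(C)=C)CC(=O)[C@H]2[C@]1(C)CCC[C@@](C)(C(=O)OC)[C@H]1C(=O)OC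
F4 | step 11 | methyl (1R,2R,5S)-5-(3-chloroprop-1-en-2-yl)-2-[(1S,2S,3R)-2,3-bis(methoxycarbonyl)-1,3-dimethylcyclohexyl]-3-oxocyclohexane-1-carboxylate | COC(=O)[C@@H]2C[C@H](C(=C)CCl)CC(=O)[C@H]2[C@]1(C)CCC[C@@](C)(C(=O)OC)[C@H]1C(=O)OC
F5 | step 12 | (1R,2S,3S)-3-[(1R,2S,5S)-1-carboxy-6-methylidene-3-oxobicyclo[3.2.1]octan-2-yl]-1,3-dimethylcyclohexane-1,2-dicarboxylic acid | C=C1C[C@]2(C(=O)O)C[C@H]1CC(=O)[C@H]2[C@]1(C)CCC[C@@](C)(C(=O)O)[C@H]1C(=O)O
F6 | step 12 | cis C6/C19 cyclic anhydride of F5 with free C7 carboxylic acid | C=C1C[C@]2(C(=O)O)C[C@H]1CC(=O)[C@H]2[C@]1(C)CCC[C@@]3(C)C(=O)OC(=O)[C@@H]13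
F7 | step 12 | S-ethyl C7 thioester of anhydride F6 | C=C1C[C@]2(C(=O)SCC)C[C@H]1CC(=O)[C@H]2[C@]1(C)CCC[C@@]3(C)C(=O)OC(=O)[C@@H]13
F8 | step 12 | C7 aldehyde with cis C6/C19 cyclic anhydride (anhydride of 27) | C=C1C[C@]2(C=O)C[C@H]1CC(=O)[C@H]2[C@]1(C)CCC[C@@]3(C)C(=O)OC(=O)[C@@H]13
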